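**Retrosynthetic overview**

1. The target is a depside. Its ring B carries oxygen on C2 and C4 on either side of C3–H, and the ester carbon C1 sits next to the propyl-bearing C6. This pattern maps onto a 1,1,3-trioxygenated butadiene (C2 to C5) joined to a hex-2-ynoate (C1, C6).
2. Last operations: O-methylation of the chelated C2–OH of ring B, then hydrogenolysis of the two benzyl ethers on ring A.
3. Key disconnection: C1–C2 and C5–C6 of ring B, by Diels–Alder cycloaddition and aromatization of a 3-aroyloxy-1-methoxy-1-silyloxybutadiene with methyl hex-2-ynoate; the diene already carries ring A on the future C4 oxygen.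
4. The diene comes from the E enol ester of methyl acetoacetate by γ-deprotonation and O-silylation. The enol ester comes from the ring A acid chloride, and the acid from divarinol by formylation, benzylation and Pinnick oxidation.
5. Ring order: ring A is bought with divarinol; ring B is the only ring made, in step 7.

Key step: step 7

Assumption: the enol ester of step 5 is drawn as its E isomer (aroyloxy group trans to the ester). This isomer is chosen because its methyl group lies syn to the ester carbonyl and its vinyl hydrogen is syn to the aroyloxy group, which should favour γ-deprotonation over anti elimination. Any Z isomer formed beside it should lead to the same diene, since the but-2-enoate double bond becomes the central single bond of the diene.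

**Route**

Step 1
Reactants: 1 divarinol (5-propylbenzene-1,3-diol)
Product: 3 2,4-dihydroxy-6-propylbenzaldehyde, via aryl iminium chloride 2 (not isolated)
Conditions: POCl3, DMF, 0 °C → rt; then H2O, 50 °C
Reagents that add atoms: N,N-dimethylformamide, CN(C)C=O; water, O
Why: Vilsmeier–Haack formylation, in which the chloroiminium ion from POCl3 and DMF should attack the resorcinol at C4 (para to one hydroxyl, ortho to the other) and the aryl iminium salt is hydrolysed to the aldehyde on aqueous work-up.

Step 2
Reactants: 3 2,4-dihydroxy-6-propylbenzaldehyde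
Product: 4 2,4-bis(benzyloxy)-6-propylbenzaldehyde
Conditions: BnBr, K2CO3, DMF, 60 °C
Reagents that add atoms: benzyl bromide, BrCc1ccccc1
Why: Williamson ether synthesis, in which excess benzyl bromide and K2CO3 in DMF should alkylate both phenols, including the hydrogen-bonded one ortho to the aldehyde.

Step 3
Reactants: 4 2,4-bis(benzyloxy)-6-propylbenzaldehyde
Product: 5 2,4-bis(benzyloxy)-6-propylbenzoic acid
Conditions: NaClO2, NaH2PO4, 2-methylbut-2-ene, t-BuOH/H2O, rt
Reagents that add atoms: sodium chlorite, [Na+].[O-]Cl=O
Why: Pinnick oxidation converts the aryl aldehyde into the acid under buffered conditions, and 2-methylbut-2-ene traps the hypochlorous acid so that the electron-rich ring should not be chlorinated.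

Step 4
Reactants: 5 2,4-bis(benzyloxy)-6-propylbenzoic acid
Product: 6 2,4-bis(benzyloxy)-6-propylbenzoyl chloride
Conditions: (COCl)2, DMF (cat.), CH2Cl2, 0 °C → rt; concentrated and used crude
Reagents that add atoms: oxalyl chloride, O=C(Cl)C(Cl)=O
Why: Acid chloride formation through the catalytic chloroiminium species is mild enough for benzyl ethers and is routine for 2,6-disubstituted benzoic acids.

Step 5
Reactants: 6 2,4-bis(benzyloxy)-6-propylbenzoyl chloride; 7 methyl acetoacetate (methyl 3-oxobutanoate)
Product: 8 methyl (E)-3-[2,4-bis(benzyloxy)-6-propylbenzoyloxy]but-2-enoate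
Conditions: Et3N, DMPU, CH2Cl2, 0 °C → rt
Reagents that add atoms: none
Why: O-Acylation of a β-keto ester enolate by an aroyl chloride (enol ester formation) is favoured over C-acylation when no chelating metal is present, the open ammonium enolate in a dipolar aprotic medium should give mainly the E enol ester, and the electron-rich acyl chloride should react through an acylium-like transition state that tolerates its two ortho substituents.

Step 6
Reactants: 8 methyl (E)-3-[2,4-bis(benzyloxy)-6-propylbenzoyloxy]but-2-enoate
Product: 10 (3Z)-4-(tert-butyldimethylsilyloxy)-4-methoxybuta-1,3-dien-2-yl 2,4-bis(benzyloxy)-6-propylbenzoate, via lithium dienolate 9 (not isolated)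
Conditions: LiN(iPr)2 (1.05 equiv), THF, −78 °C; then TBSCl, DMPU, −78 → 0 °C; non-aqueous work-up
Reagents that add atoms: tert-butyldimethylsilyl chloride, CC(C)(C)[Si](C)(C)Cl
Why: Vinylogous ester enolization followed by O-silylation is the standard entry to 1-alkoxy-1-silyloxybuta-1,3-dienes from 3-oxygenated but-2-enoates; here the methyl group is syn to the ester carbonyl for directed γ-deprotonation, the doubly ortho-substituted aroyl carbonyl is shielded from the amide base, and the in-plane C–O bond of the enol ester is orthogonal to the dienolate π system, which should disfavour β-elimination.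

Step 7
Reactants: 10 (3Z)-4-(tert-butyldimethylsilyloxy)-4-methoxybuta-1,3-dien-2-yl 2,4-bis(benzyloxy)-6-propylbenzoate; 11 methyl hex-2-ynoate
Product: 14 methyl 4-[2,4-bis(benzyloxy)-6-propylbenzoyloxy]-2-hydroxy-6-propylbenzoate, via cyclohexa-1,4-diene cycloadduct 12 (not isolated), via cyclohexadienone tautomer 13 (not isolated)
Conditions: toluene, 120 °C, sealed tube (excess 11); then TsOH·H2O (cat.), CH2Cl2, rt
Reagents that add atoms: none
Why: Thermal normal-demand Diels–Alder cycloaddition in which the diene is a vinylogous ketene acetal with its largest HOMO coefficient on the CH2 terminus, so this carbon should bond first to the propyl-bearing β-carbon of the ynoate and the ketene-acetal carbon then to the α-carbon, an asynchronous concerted [4+2] that forms C5–C6 and C1–C2 of ring B. The closest known reaction type is the cycloaddition–aromatization of 1-alkoxy-1-silyloxybuta-1,3-dienes with alkynoates to give salicylates; the 3-aroyloxy group is a weaker donor than the 3-alkoxy or 3-silyloxy groups of the usual dienes but polarizes the diene in the same sense. Ring B is closed as a six-membered carbocycle in one intermolecular [4+2] event that gives cyclohexa-1,4-diene 12; under the acid its mixed ketal should collapse to the carbonyl of 13 with loss of tert-butyl(methoxy)dimethylsilane, and 13 tautomerizes to the hydrogen-bonded 2-hydroxybenzoate. No stereocentre is kept, since the ketal carbon of 12 is racemic and becomes planar on aromatization. The selectivity needed is regiochemical, and the matched polarization (donor terminus to β-carbon) places the ester carbon between C–OH and C–propyl; the hindered aryl ester of ring A and the benzyl ethers should be inert to the heat and the mild acid.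

Step 8
Reactants: 14 methyl 4-[2,4-bis(benzyloxy)-6-propylbenzoyloxy]-2-hydroxy-6-propylbenzoate
Product: 15 methyl 4-[2,4-bis(benzyloxy)-6-propylbenzoyloxy]-2-methoxy-6-propylbenzoate
Conditions: MeI, K2CO3, DMF, rt
Reagents that add atoms: iodomethane, CI
Why: Williamson O-methylation of the only free phenol, in which the hydrogen bond to the ester slows but should not prevent alkylation in DMF and the doubly ortho-substituted aryl ester of ring A resists the carbonate.

Step 9
Reactants: 15 methyl 4-[2,4-bis(benzyloxy)-6-propylbenzoyloxy]-2-methoxy-6-propylbenzoate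
Product: 16 methyl 4-(2,4-dihydroxy-6-propylbenzoyloxy)-2-methoxy-6-propylbenzoate (CNP0177078.0)
Conditions: H2 (1 atm), Pd/C, EtOAc, rt
Reagents that add atoms: none
Why: Catalytic hydrogenolysis should cleave the two benzyl ethers and leave the aryl ester, the methyl ester and the methyl ether untouched, giving the target, which has no stereocentre.

**Compound list**

1 | divarinol (5-propylbenzene-1,3-diol) | CCCc1cc(O)cc(O)c1 | starting material
2 | [(2,4-dihydroxy-6-propylphenyl)methylidene]dimethylammonium chloride (not isolated) | CCCc1cc(O)cc(O)c1C=[N+](C)C.[Cl-] | intermediate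
3 | 2,4-dihydroxy-6-propylbenzaldehyde | CCCc1cc(O)cc(O)c1C=O | intermediate
4 | 2,4-bis(benzyloxy)-6-propylbenzaldehyde | CCCc1cc(OCc2ccccc2)cc(OCc2ccccc2)c1C=O | intermediate
5 | 2,4-bis(benzyloxy)-6-propylbenzoic acid | CCCc1cc(OCc2ccccc2)cc(OCc2ccccc2)c1C(=O)O | intermediate
6 | 2,4-bis(benzyloxy)-6-propylbenzoyl chloride | CCCc1cc(OCc2ccccc2)cc(OCc2ccccc2)c1C(=O)Cl | intermediate
7 | methyl acetoacetate (methyl 3-oxobutanoate) | CC(=O)CC(=O)OC | starting material
8 | methyl (E)-3-[2,4-bis(benzyloxy)-6-propylbenzoyloxy]but-2-enoate | C/C(OC(=O)c1c(CCC)cc(OCc2ccccc2)cc1OCc1ccccc1)=C\C(=O)OC | intermediate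
9 | lithium (1E)-3-[2,4-bis(benzyloxy)-6-propylbenzoyloxy]-1-methoxybuta-1,3-dien-1-olate (not isolated) | [Li+].C=C(OC(=O)c1c(CCC)cc(OCc2ccccc2)cc1OCc1ccccc1)/C=C(/OC)[O-] | intermediate
10 | (3Z)-4-(tert-butyldimethylsilyloxy)-4-methoxybuta-1,3-dien-2-yl 2,4-bis(benzyloxy)-6-propylbenzoate | C=C(OC(=O)c1c(CCC)cc(OCc2ccccc2)cc1OCc1ccccc1)/C=C(/OC)O[Si](C)(C)C(C)(C)C | intermediate
11 | methyl hex-2-ynoate | CCCC#CC(=O)OC | starting material
12 | methyl 4-[2,4-bis(benzyloxy)-6-propylbenzoyloxy]-6-(tert-butyldimethylsilyloxy)-6-methoxy-2-propylcyclohexa-1,4-diene-1-carboxylate (racemic, not isolated) | COC(=O)C1=C(CCC)CC(OC(=O)c2c(CCC)cc(OCc3ccccc3)cc2OCc2ccccc2)=CC1(OC)O[Si](C)(C)C(C)(C)C | intermediate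
13 | methyl 4-[2,4-bis(benzyloxy)-6-propylbenzoyloxy]-6-oxo-2-propylcyclohexa-1,4-diene-1-carboxylate (not isolated) | COC(=O)C1=C(CCC)CC(OC(=O)c2c(CCC)cc(OCc3ccccc3)cc2OCc2ccccc2)=CC1=O | intermediate
14 | methyl 4-[2,4-bis(benzyloxy)-6-propylbenzoyloxy]-2-hydroxy-6-propylbenzoate | CCCc1cc(OCc2ccccc2)cc(OCc2ccccc2)c1C(=O)Oc1cc(CCC)c(C(=O)OC)c(O)c1 | intermediate
15 | methyl 4-[2,4-bis(benzyloxy)-6-propylbenzoyloxy]-2-methoxy-6-propylbenzoate | CCCc1cc(OCc2ccccc2)cc(OCc2ccccc2)c1C(=O)Oc1cc(CCC)c(C(=O)OC)c(OC)c1 | intermediate
16 | methyl 4-(2,4-dihydroxy-6-propylbenzoyloxy)-2-methoxy-6-propylbenzoate | CCCc1cc(O)cc(O)c1C(=O)Oc1cc(CCC)c(C(=O)OC)c(OC)c1 | target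

**Step count**

Total: 9 steps. Longest linear sequence: 9 steps (1 to 16); compounds 7 and 11 are bought.

**Steps most likely to fail**

Step 7. The β-propyl ynoate is a weak dienophile, so thermal decomposition or hydrolysis of the ketene acetal, or oligomerization of the diene, may outrun the cycloaddition. The fallback sets out from 10 and replaces 11 by its allene isomer, methyl hexa-2,3-dienoate F1, whose conjugated double bond is a much better dienophile. F1 would be made from butanoyl chloride and methyl (triphenylphosphoranylidene)acetate with Et3N in CH2Cl2 by a Wittig reaction. Cycloaddition of 10 and F1 in toluene at rt to 60 °C should follow the same regiochemistry (CH2 terminus to the central allene carbon) and give methyl 4-[2,4-bis(benzyloxy)-6-propylbenzoyloxy]-2-(tert-butyldimethylsilyloxy)-2-methoxy-6-propylidenecyclohex-3-ene-1-carboxylate F2 as a mixture of stereoisomers. TsOH in CH2Cl2 should then remove the silyl methyl ether and move the exocyclic double bond into the ring, and the route is rejoined at 14.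

Step 6. The dienolate may lose the aroyloxy group by β-elimination, the vinyl hydrogen may be removed with fragmentation, the benzylic CH2 of the ring A propyl group may be deprotonated instead, or the amide may add to the enoate. The fallback sets out from 7 and attaches ring A after the cycloaddition. Silylation of 7 with TMSCl and Et3N should give methyl 3-(trimethylsilyloxy)but-2-enoate F3, and LiN(iPr)2 followed by TMSCl in THF at −78 °C should give 1-methoxy-1,3-bis(trimethylsilyloxy)buta-1,3-diene F4, a diene of established use. Heating F4 with 11 should give methyl 6-methoxy-2-propyl-4,6-bis(trimethylsilyloxy)cyclohexa-1,4-diene-1-carboxylate F5, and acidic work-up should aromatize and desilylate it to methyl 2,4-dihydroxy-6-propylbenzoate F6. Acylation of the free 4-hydroxyl of F6 with acid 5 and (CF3CO)2O in toluene, the chelated 2-hydroxyl staying untouched, rejoins the route at 14.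

Step 5. Acyl transfer at the doubly ortho-substituted carbonyl may be slow, so that C-acylation, hydrolysis of the acid chloride or loss of the E geometry competes. The fallback sets out from 5 and forms the oxygen–vinyl bond instead, so that the hindered carbonyl is never attacked. Acid 5 would be added across methyl but-2-ynoate with Ph3PAuCl and AgOSO2CF3 (catalytic) in toluene at 60 °C, an anti hydro-acyloxylation at the β-carbon that should give methyl (Z)-3-[2,4-bis(benzyloxy)-6-propylbenzoyloxy]but-2-enoate F7. Deprotonation of F7 with LiN(iPr)2 in THF/DMPU at −78 °C and silylation with TBSCl rejoins the route at 10.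

**Further compounds**

F1 | step 7 | methyl hexa-2,3-dienoate (racemic) | CCC=C=CC(=O)OC
F2 | step 7 | methyl 4-[2,4-bis(benzyloxy)-6-propylbenzoyloxy]-2-(tert-butyldimethylsilyloxy)-2-methoxy-6-propylidenecyclohex-3-ene-1-carboxylate (mixture of stereoisomers) | COC(=O)C1C(=CCC)CC(OC(=O)c2c(CCC)cc(OCc3ccccc3)cc2OCc2ccccc2)=CC1(OC)O[Si](C)(C)C(C)(C)C
F3 | step 6 | methyl 3-(trimethylsilyloxy)but-2-enoate (E/Z mixture) | CC(O[Si](C)(C)C)=CC(=O)OC
F4 | step 6 | 1-methoxy-1,3-bis(trimethylsilyloxy)buta-1,3-diene | C=C(O[Si](C)(C)C)C=C(OC)O[Si](C)(C)C
F5 | step 6 | methyl 6-methoxy-2-propyl-4,6-bis(trimethylsilyloxy)cyclohexa-1,4-diene-1-carboxylate (racemic) | COC(=O)C1=C(CCC)CC(O[Si](C)(C)C)=CC1(OC)O[Si](C)(C)C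
F6 | step 6 | methyl 2,4-dihydroxy-6-propylbenzoate | CCCc1cc(O)cc(O)c1C(=O)OC
F7 | step 5 | methyl (Z)-3-[2,4-bis(benzyloxy)-6-propylbenzoyloxy]but-2-enoate | C/C(OC(=O)c1c(CCC)cc(OCc2ccccc2)cc1OCc1ccccc1)=C/C(=O)OC
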